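**Retrosynthetic overview**

1. The target is (17R)-1,5,10-trimethyl-17-tridecyl-1,5,10,14-tetraazacycloheptadecan-15-one, numbered N1 (the N-methyl nitrogen on the stereocentre C17), C2–C4, N5(Me), C6–C9, N10(Me), C11–C13, N14–H, C15=O, C16; it has one ring (17-membered) and one stereocentre.
2. Last disconnection: C2 is taken up to the amide level (tertiary lactam N1–C2=O), to be deoxygenated chemoselectively beside the secondary lactam N14–C15=O.
3. Key disconnection: the ring is closed at C3–C4 by a three-component decarboxylative Mannich macrocyclisation; N5–H and formaldehyde give the iminium N5=C4, which is attacked by C3 of an N1-malonyl half acid, and the activating carboxyl group leaves as CO2 in the same operation.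
4. Enabling feature: the 1,3-diamine unit N1–C2–C3–C4–N5 of the ring is a Mannich retron (C4 is alpha to the tertiary amine N5; C3 is beta to N1 and alpha to a carbonyl once C2 is an amide), and the open-chain precursor is a head-to-tail ammonium carboxylate that folds the chain for closure.
5. The seco acid comes from three pieces: an (R)-3-(methylamino)hexadecanoyl unit (sulfinimine/titanium enolate addition sets C17), a mono-Cbz triamine from N,N'-dimethylbutane-1,4-diamine, and monobenzyl malonate.

Key step: step 12

Remark: tetradecanal, (R)-2-methylpropane-2-sulfinamide, methyl acetate, N,N'-dimethylbutane-1,4-diamine, N-(3-bromopropyl)phthalimide and monobenzyl malonate are taken as commercial.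

**Route**

Step 1
Reactants: 1 tetradecanal; 2 (R)-2-methylpropane-2-sulfinamide
Product: 3 (R,E)-2-methyl-N-tetradecylidenepropane-2-sulfinamide
Conditions: Ti(OEt)4 (2 equiv), THF, 23 °C
Reagents that add atoms: none
Why: Condensation of an aldehyde with tert-butanesulfinamide (Ellman sulfinimine formation), driven by the water-scavenging Lewis acid, should give the E-aldimine with the sulfur configuration intact.

Step 2
Reactants: 3 (R,E)-2-methyl-N-tetradecylidenepropane-2-sulfinamide; 4 methyl acetate
Product: 7 methyl (3R)-3-{[(R)-tert-butylsulfinyl]amino}hexadecanoate, via lithium enolate of methyl acetate 5 (not isolated), via triisopropoxytitanium enolate of methyl acetate 6 (not isolated)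
Conditions: LiN(i-Pr)2, THF, −78 °C; ClTi(Oi-Pr)3; then 3, −78 °C; aq. NH4Cl
Reagents that add atoms: none
Why: Mannich-type addition of a titanium ester enolate to a tert-butanesulfinyl aldimine through a closed chair (Zimmerman–Traxler) transition state with titanium bound to the sulfinyl oxygen should deliver the enolate to the Si face of the (R)-sulfinyl imine and so set the (3R) centre under auxiliary control.

Step 3
Reactants: 7 methyl (3R)-3-{[(R)-tert-butylsulfinyl]amino}hexadecanoate
Product: 8 methyl (3R)-3-{[(R)-tert-butylsulfinyl](methyl)amino}hexadecanoate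
Conditions: LiN(SiMe3)2, THF, −78 °C; MeI, DMF, −78 → 0 °C
Reagents that add atoms: iodomethane, CI
Why: N-Alkylation (SN2) of the lithiated sulfinamide, whose N–H is far more acidic than the ester alpha C–H, should install the N-methyl group without touching either stereocentre.

Step 4
Reactants: 8 methyl (3R)-3-{[(R)-tert-butylsulfinyl](methyl)amino}hexadecanoate
Product: 9 (3R)-3-{[(R)-tert-butylsulfinyl](methyl)amino}hexadecanoic acid
Conditions: LiOH, THF/MeOH/H2O, 23 °C; then AcOH to pH 5
Reagents that add atoms: lithium hydroxide, [Li+].[OH-]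
Why: Ester saponification should proceed cleanly because the sulfinamide is stable to base, and the weakly acidic work-up spares the acid-labile N–S bond.

Step 5
Reactants: 10 N,N'-dimethylbutane-1,4-diamine
Product: 11 benzyl methyl[4-(methylamino)butyl]carbamate
Conditions: CbzCl (0.3 equiv), CH2Cl2, −20 → 23 °C; aq. NaOH
Reagents that add atoms: benzyl chloroformate, O=C(Cl)OCc1ccccc1
Why: Carbamate formation with the symmetrical diamine in large excess should favour monoprotection, the excess diamine being removed by aqueous extraction.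

Step 6
Reactants: 11 benzyl methyl[4-(methylamino)butyl]carbamate; 12 N-(3-bromopropyl)phthalimide
Product: 13 benzyl (4-{[3-(1,3-dioxoisoindolin-2-yl)propyl](methyl)amino}butyl)(methyl)carbamate
Conditions: K2CO3, MeCN, 60 °C
Reagents that add atoms: none
Why: SN2 N-alkylation of the secondary amine by a primary bromide carrying a Gabriel-protected nitrogen should give the tertiary amine.

Step 7
Reactants: 13 benzyl (4-{[3-(1,3-dioxoisoindolin-2-yl)propyl](methyl)amino}butyl)(methyl)carbamate
Product: 14 benzyl {4-[(3-aminopropyl)(methyl)amino]butyl}(methyl)carbamate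
Conditions: N2H4·H2O, EtOH, 60 °C
Reagents that add atoms: none
Why: Hydrazinolysis of the phthalimide (Gabriel synthesis, Ing–Manske procedure) should free the primary amine while the benzyl carbamate stays intact.

Step 8
Reactants: 9 (3R)-3-{[(R)-tert-butylsulfinyl](methyl)amino}hexadecanoic acid; 14 benzyl {4-[(3-aminopropyl)(methyl)amino]butyl}(methyl)carbamate
Product: 16 benzyl N-methyl-N-{4-[methyl(3-{[(3R)-3-{[(R)-tert-butylsulfinyl](methyl)amino}hexadecanoyl]amino}propyl)amino]butyl}carbamate, via benzotriazol-1-yl active ester 15 (not isolated)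
Conditions: EDC·HCl, HOBt, i-Pr2NEt, CH2Cl2, 0 → 23 °C
Reagents that add atoms: none
Why: Carbodiimide/HOBt amide coupling with the only acylatable nitrogen (the primary amine) should be clean, and the stereocentre, beta to the activated carbonyl, cannot epimerise.

Step 9
Reactants: 16 benzyl N-methyl-N-{4-[methyl(3-{[(3R)-3-{[(R)-tert-butylsulfinyl](methyl)amino}hexadecanoyl]amino}propyl)amino]butyl}carbamate
Product: 17 benzyl N-methyl-N-{4-[methyl(3-{[(3R)-3-(methylamino)hexadecanoyl]amino}propyl)amino]butyl}carbamate
Conditions: HCl (4 M in dioxane), MeOH, 0 °C; then aq. Na2CO3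
Reagents that add atoms: none
Why: Acidic methanolysis of the sulfinamide N–S bond (standard removal of the sulfinyl auxiliary) should free the N-methylamine while the Cbz group and the amide survive.

Step 10
Reactants: 17 benzyl N-methyl-N-{4-[methyl(3-{[(3R)-3-(methylamino)hexadecanoyl]amino}propyl)amino]butyl}carbamate; 18 3-(benzyloxy)-3-oxopropanoic acid (monobenzyl malonate)
Product: 20 benzyl 3-{methyl[(3R)-1-{[3-({4-[(benzyloxycarbonyl)(methyl)amino]butyl}(methyl)amino)propyl]amino}-1-oxohexadecan-3-yl]amino}-3-oxopropanoate, via 7-azabenzotriazol-1-yl active ester 19 (not isolated)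
Conditions: EDC·HCl, HOAt, i-Pr2NEt, CH2Cl2, 0 → 23 °C
Reagents that add atoms: none
Why: Carbodiimide/HOAt amide coupling should acylate the hindered N-methylamine, the only N–H amine present, and so install the malonyl unit as its benzyl half ester.

Step 11
Reactants: 20 benzyl 3-{methyl[(3R)-1-{[3-({4-[(benzyloxycarbonyl)(methyl)amino]butyl}(methyl)amino)propyl]amino}-1-oxohexadecan-3-yl]amino}-3-oxopropanoate
Product: 21 3-{methyl[(3R)-1-({3-[methyl(4-(methylamino)butyl)amino]propyl}amino)-1-oxohexadecan-3-yl]amino}-3-oxopropanoic acid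
Conditions: H2 (1 atm), Pd/C, THF/H2O, 23 °C
Reagents that add atoms: none
Why: Catalytic hydrogenolysis should remove the benzyl ester and the Cbz group in one operation and give the zwitterionic seco amino acid, which is used without heating.

Step 12
Reactants: 21 3-{methyl[(3R)-1-({3-[methyl(4-(methylamino)butyl)amino]propyl}amino)-1-oxohexadecan-3-yl]amino}-3-oxopropanoic acid
Product: 24 (17R)-1,5,10-trimethyl-17-tridecyl-1,5,10,14-tetraazacycloheptadecane-2,15-dione, via N-methyleneiminium carboxylate 22 (not isolated), via macrocyclic malonamic acid 23 (not isolated)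
Conditions: CH2O (37% aq., 1.05 equiv, slow addition), MeCN/H2O (9:1), 1 mM, 23 °C, then 70 °C
Reagents that add atoms: formaldehyde, C=O
Why: Proposed new method: the secondary amine N5–H of 21 (the only N–H amine; N10 is tertiary, N1 and N14 are amide nitrogens) should condense with formaldehyde to the iminium ion 22, whose carbon C4 is attacked by the enol of the malonamic acid at C3, the only doubly activated C–H position, forming the C3–C4 bond and the 17-membered ring, after which the alpha-(aminomethyl)malonamic acid 23 loses CO2 on warming so that the activating group leaves in the same operation. The closest known reaction type is the Mannich reaction of malonic acid and its half esters with formaldehyde and secondary amines to give beta-amino acids and esters, together with the decarboxylative Mannich addition of malonic half thioesters to imines; new here is its use as a macrocyclisation. The ring closes in a 17-endo-trig mode at the iminium C=N bond (both C4 and N5 end up in the ring), the nucleophilic carbon C3 lying between the C2 amide and the exocyclic carboxyl group. No new stereocentre remains, because C3 of 23 is stereogenic only until decarboxylation, and C17 carries no acidic hydrogen and bears an amide nitrogen that cannot leave by retro-Michael reaction. Ring closure over oligomerisation should be secured by the 1 mM concentration with slow addition of one equivalent of formaldehyde, by the internal ammonium–carboxylate ion pair that brings the chain ends together, and by the reversibility of the Mannich addition before the irreversible decarboxylation, which lets open oligomers return to the cyclic monomer; a second aminomethylation at C3 is suppressed because decarboxylation removes the activation after the first C–C bond.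

Step 13
Reactants: 24 (17R)-1,5,10-trimethyl-17-tridecyl-1,5,10,14-tetraazacycloheptadecane-2,15-dione
Product: 26 (17R)-1,5,10-trimethyl-17-tridecyl-1,5,10,14-tetraazacycloheptadecan-15-one, via macrocyclic enamine 25 (not isolated)
Conditions: IrCl(CO)(PPh3)2 (2 mol %), (Me2HSi)2O, toluene, 23 °C; then NaBH(OAc)3, AcOH, CH2Cl2, 0 → 23 °C
Reagents that add atoms: none
Why: Iridium-catalysed hydrosilylation with IrCl(CO)(PPh3)2 converts tertiary amides into N,O-silyl hemiaminals and enamines while leaving secondary amides untouched, and protonation/hydride reduction of enamine 25 (as in a reductive amination) should then give the amine at C2 without affecting the N14–C15 lactam or C17.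

**Compound list**

1 | tetradecanal | CCCCCCCCCCCCCC=O | starting material
2 | (R)-2-methylpropane-2-sulfinamide | CC(C)(C)[S@](N)=O | starting material
3 | (R,E)-2-methyl-N-tetradecylidenepropane-2-sulfinamide | CCCCCCCCCCCCC/C=N/[S@](=O)C(C)(C)C | intermediate
4 | methyl acetate | CC(=O)OC | starting material
5 | lithium enolate of methyl acetate (lithium 1-methoxyethenolate) | [Li]OC(=C)OC | intermediate (not isolated)
6 | triisopropoxytitanium enolate of methyl acetate | C=C(OC)O[Ti](OC(C)C)(OC(C)C)OC(C)C | intermediate (not isolated)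
7 | methyl (3R)-3-{[(R)-tert-butylsulfinyl]amino}hexadecanoate | CCCCCCCCCCCCC[C@@H](N[S@](=O)C(C)(C)C)CC(=O)OC | intermediate
8 | methyl (3R)-3-{[(R)-tert-butylsulfinyl](methyl)amino}hexadecanoate | CCCCCCCCCCCCC[C@@H](N(C)[S@](=O)C(C)(C)C)CC(=O)OC | intermediate
9 | (3R)-3-{[(R)-tert-butylsulfinyl](methyl)amino}hexadecanoic acid | CCCCCCCCCCCCC[C@@H](N(C)[S@](=O)C(C)(C)C)CC(=O)O | intermediate
10 | N,N'-dimethylbutane-1,4-diamine | CNCCCCNC | starting material
11 | benzyl methyl[4-(methylamino)butyl]carbamate | CNCCCCN(C)C(=O)OCc1ccccc1 | intermediate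
12 | N-(3-bromopropyl)phthalimide | BrCCCN1C(=O)c2ccccc2C1=O | starting material
13 | benzyl (4-{[3-(1,3-dioxoisoindolin-2-yl)propyl](methyl)amino}butyl)(methyl)carbamate | O=C1c2ccccc2C(=O)N1CCCN(C)CCCCN(C)C(=O)OCc1ccccc1 | intermediate
14 | benzyl {4-[(3-aminopropyl)(methyl)amino]butyl}(methyl)carbamate | NCCCN(C)CCCCN(C)C(=O)OCc1ccccc1 | intermediate
15 | benzotriazol-1-yl (3R)-3-{[(R)-tert-butylsulfinyl](methyl)amino}hexadecanoate | CCCCCCCCCCCCC[C@@H](N(C)[S@](=O)C(C)(C)C)CC(=O)On1nnc2ccccc12 | intermediate (not isolated)
16 | benzyl N-methyl-N-{4-[methyl(3-{[(3R)-3-{[(R)-tert-butylsulfinyl](methyl)amino}hexadecanoyl]amino}propyl)amino]butyl}carbamate | CCCCCCCCCCCCC[C@@H](N(C)[S@](=O)C(C)(C)C)CC(=O)NCCCN(C)CCCCN(C)C(=O)OCc1ccccc1 | intermediate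
17 | benzyl N-methyl-N-{4-[methyl(3-{[(3R)-3-(methylamino)hexadecanoyl]amino}propyl)amino]butyl}carbamate | CCCCCCCCCCCCC[C@@H](NC)CC(=O)NCCCN(C)CCCCN(C)C(=O)OCc1ccccc1 | intermediate
18 | 3-(benzyloxy)-3-oxopropanoic acid (monobenzyl malonate) | OC(=O)CC(=O)OCc1ccccc1 | starting material
19 | benzyl 7-azabenzotriazol-1-yl malonate (active ester of 18) | O=C(CC(=O)OCc1ccccc1)On1nnc2cccnc12 | intermediate (not isolated)
20 | benzyl 3-{methyl[(3R)-1-{[3-({4-[(benzyloxycarbonyl)(methyl)amino]butyl}(methyl)amino)propyl]amino}-1-oxohexadecan-3-yl]amino}-3-oxopropanoate | CCCCCCCCCCCCC[C@@H](N(C)C(=O)CC(=O)OCc1ccccc1)CC(=O)NCCCN(C)CCCCN(C)C(=O)OCc1ccccc1 | intermediate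
21 | 3-{methyl[(3R)-1-({3-[methyl(4-(methylamino)butyl)amino]propyl}amino)-1-oxohexadecan-3-yl]amino}-3-oxopropanoic acid | CCCCCCCCCCCCC[C@@H](N(C)C(=O)CC(=O)O)CC(=O)NCCCN(C)CCCCNC | intermediate
22 | N-methyleneiminium carboxylate of 21 (zwitterion) | CCCCCCCCCCCCC[C@@H](N(C)C(=O)CC(=O)[O-])CC(=O)NCCCN(C)CCCC[N+](C)=C | intermediate (not isolated)
23 | (17R)-1,5,10-trimethyl-2,15-dioxo-17-tridecyl-1,5,10,14-tetraazacycloheptadecane-3-carboxylic acid (C3 epimers) | CCCCCCCCCCCCC[C@@H]1CC(=O)NCCCN(C)CCCCN(C)CC(C(=O)O)C(=O)N1C | intermediate (not isolated)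
24 | (17R)-1,5,10-trimethyl-17-tridecyl-1,5,10,14-tetraazacycloheptadecane-2,15-dione | CCCCCCCCCCCCC[C@@H]1CC(=O)NCCCN(C)CCCCN(C)CCC(=O)N1C | intermediate
25 | (17R)-1,5,10-trimethyl-17-tridecyl-1,5,10,14-tetraazacycloheptadec-2-en-15-one (alkene geometry not defined) | CCCCCCCCCCCCC[C@@H]1CC(=O)NCCCN(C)CCCCN(C)CC=CN1C | intermediate (not isolated)
26 | (17R)-1,5,10-trimethyl-17-tridecyl-1,5,10,14-tetraazacycloheptadecan-15-one | CCCCCCCCCCCCC[C@@H]1CC(=O)NCCCN(C)CCCCN(C)CCCN1C | target

**Step count and risks**

Total step count: 13. Longest linear sequence: 10 steps (steps 1–4 and 8–13); steps 5–7 build the triamine piece that enters at step 8.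

Steps most likely to fail:

1. Step 12 (proposed new method). Intermolecular Mannich addition could lead to oligomerisation, or the malonamic acid could decarboxylate before the C–C bond forms, leaving an unreactive acetamide. Fallback by known chemistry, setting out from 17 and returning at 24: the N-methylamine of 17 would be acylated with 3-chloropropanoyl chloride (CH2Cl2/aq. NaHCO3, 0 °C) to give benzyl N-{4-[(3-{[(3R)-3-[(3-chloropropanoyl)(methyl)amino]hexadecanoyl]amino}propyl)(methyl)amino]butyl}-N-methylcarbamate F1. Hydrogenolysis of the Cbz group in the presence of HCl (H2, Pd/C, MeOH) would give (3R)-3-[(3-chloropropanoyl)(methyl)amino]-N-(3-{methyl[4-(methylamino)butyl]amino}propyl)hexadecanamide F2, handled as its dihydrochloride. Slow addition of this salt to K2CO3/NaI in MeCN at 1 mM and 60 °C should close the ring to 24 by elimination to the acrylamide and intramolecular aza-Michael addition (or direct N-alkylation) of the freed N-methylamine. The route then continues with step 13.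

2. Step 13. Chemoselectivity could be lost by hydrosilylation of the secondary lactam, or the ring could open by beta-elimination of the N5 amine at the enamine/iminium stage before hydride delivery. Fallback, setting out from 17 and returning at 26: aza-Michael addition of the N-methylamine of 17 to acrolein (CH2Cl2, 0 °C) would give benzyl N-methyl-N-{4-[methyl(3-{[(3R)-3-[methyl(3-oxopropyl)amino]hexadecanoyl]amino}propyl)amino]butyl}carbamate F3. Hydrogenolysis of its Cbz group under high dilution (H2, Pd/C, AcOH, MeOH, 2 mM) with in-situ intramolecular reductive amination should then form the macrocycle directly at the amine oxidation level, so that no amide has to be reduced.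

3. Step 3. The lithiated sulfinamide could undergo retro-Mannich fragmentation or beta-elimination, eroding the configuration at the carbinamine carbon, or methylation could be incomplete. Fallback (Fukuyama sequence), setting out from 7 and returning at 17:
   - HCl/MeOH would remove the sulfinyl group to give methyl (3R)-3-aminohexadecanoate F4.
   - 2-Nitrobenzenesulfonyl chloride/Et3N would give methyl (3R)-3-[(2-nitrophenyl)sulfonylamino]hexadecanoate F5.
   - MeI/K2CO3/DMF would give methyl (3R)-3-[methyl(2-nitrophenylsulfonyl)amino]hexadecanoate F6.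
   - LiOH would give (3R)-3-[methyl(2-nitrophenylsulfonyl)amino]hexadecanoic acid F7.
   - EDC/HOBt coupling with 14 would give benzyl N-methyl-N-{4-[methyl(3-{[(3R)-3-[methyl(2-nitrophenylsulfonyl)amino]hexadecanoyl]amino}propyl)amino]butyl}carbamate F8.
   - PhSH/K2CO3 in MeCN would remove the sulfonyl group to give 17.

**Further compounds**

F1 | step 12 | benzyl N-{4-[(3-{[(3R)-3-[(3-chloropropanoyl)(methyl)amino]hexadecanoyl]amino}propyl)(methyl)amino]butyl}-N-methylcarbamate | CCCCCCCCCCCCC[C@@H](N(C)C(=O)CCCl)CC(=O)NCCCN(C)CCCCN(C)C(=O)OCc1ccccc1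
F2 | step 12 | (3R)-3-[(3-chloropropanoyl)(methyl)amino]-N-(3-{methyl[4-(methylamino)butyl]amino}propyl)hexadecanamide | CCCCCCCCCCCCC[C@@H](N(C)C(=O)CCCl)CC(=O)NCCCN(C)CCCCNC
F3 | step 13 | benzyl N-methyl-N-{4-[methyl(3-{[(3R)-3-[methyl(3-oxopropyl)amino]hexadecanoyl]amino}propyl)amino]butyl}carbamate | CCCCCCCCCCCCC[C@@H](N(C)CCC=O)CC(=O)NCCCN(C)CCCCN(C)C(=O)OCc1ccccc1
F4 | step 3 | methyl (3R)-3-aminohexadecanoate | CCCCCCCCCCCCC[C@@H](N)CC(=O)OC
F5 | step 3 | methyl (3R)-3-[(2-nitrophenyl)sulfonylamino]hexadecanoate | CCCCCCCCCCCCC[C@@H](NS(=O)(=O)c1ccccc1[N+](=O)[O-])CC(=O)OC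
F6 | step 3 | methyl (3R)-3-[methyl(2-nitrophenylsulfonyl)amino]hexadecanoate | CCCCCCCCCCCCC[C@@H](N(C)S(=O)(=O)c1ccccc1[N+](=O)[O-])CC(=O)OC
F7 | step 3 | (3R)-3-[methyl(2-nitrophenylsulfonyl)amino]hexadecanoic acid | CCCCCCCCCCCCC[C@@H](N(C)S(=O)(=O)c1ccccc1[N+](=O)[O-])CC(=O)O
F8 | step 3 | benzyl N-methyl-N-{4-[methyl(3-{[(3R)-3-[methyl(2-nitrophenylsulfonyl)amino]hexadecanoyl]amino}propyl)amino]butyl}carbamate | CCCCCCCCCCCCC[C@@H](N(C)S(=O)(=O)c1ccccc1[N+](=O)[O-])CC(=O)NCCCN(C)CCCCN(C)C(=O)OCc1ccccc1
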